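**Plan**

- Numbering: lactone O1, C2 (C=O), C3 (quaternary), C4, C5 (CH2); C6 is the carbinol carbon on C4, C7 the benzylic CH2 on C3.
- Retrosynthesis: cut C3–C7 (benzylation of the C3 enediolate), then C3–OH (enolate hydroxylation), then trade C6–OH for a temporary C3–C6 bond; the resulting 6-aryl-3-oxabicyclo[3.1.0]hexan-2-one is cut at C3–C4 and C3–C6 to an E-cinnamyl diazoacetate made from ferulic acid.
- Enabling feature: C6 carries an aryl donor and C3 the lactone carbonyl, 1,3 to each other across C4, which is the pattern left when water opens the C3–C6 bond of an aryl cyclopropane fused to the five-membered lactone.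
- Forward: one rhodium carbene step closes the cyclopropane and the lactone together; water opens C3–C6; oxygen and then the vanillin-derived benzyl group go onto C3; fluoride frees the three silylated hydroxyls.
- Stereochemistry: C4 from the chiral rhodium carboxamidate (alkene face), C6 from the E-alkene (exo aryl) followed by inversion in the ring opening, C3 from benzylation anti to the C4 substituent.
- The phenol is kept as its acetate until after the opening, so that the aryl group is too weak a donor for C6 to ionise; it is exchanged for silyl before the enolate steps.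

Key step: step 5

Assumption: the S-configured carboxamidates of this family (Rh2(5S-MEPY)4, Rh2(4S-MPPIM)4) take allylic diazoacetates to the (1R,5S) bicycles, so the (1S,5R,6R) bicycle needed here is assigned to Rh2(4R-MPPIM)4; should the sense prove opposite, the antipodal catalyst is used.
Assumption: Rh2(4R-MPPIM)4, dirhodium tetrakis[methyl (4R)-2-oxo-1-(3-phenylpropanoyl)imidazolidine-4-carboxylate], a divalent rhodium carboxamidate, is prepared from the D-asparagine-derived ligand in the same way as its 4S antipode.

**Route**

Step 1
Reactants: 1 ferulic acid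
Product: 2 4-O-acetylferulic acid, (E)-3-(4-acetoxy-3-methoxyphenyl)prop-2-enoic acid
Conditions: Ac2O, pyridine, rt; aqueous work-up
Reagents that add atoms: acetic anhydride, CC(=O)OC(C)=O
Why: Pyridine-catalysed O-acylation of the phenol with the anhydride (esterification) is fast, the mixed anhydride formed transiently at the carboxylic acid is hydrolysed on aqueous work-up, and the acetoxy group installed here is the electron-poor phenol mask needed up to the ring opening.

Step 2
Reactants: 2 4-O-acetylferulic acid
Product: 4 4-O-acetylconiferyl alcohol [(E)-4-(3-hydroxyprop-1-enyl)-2-methoxyphenyl acetate], via acid chloride 3 (not isolated)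
Conditions: SOCl2, cat. DMF, toluene, 70 °C; evaporate; NaBH4, EtOAc, 0 °C → rt
Reagents that add atoms: none
Why: Conversion to the acid chloride and reduction with NaBH4 in an aprotic solvent (borohydride reduction of an acyl chloride) delivers hydride 1,2 to the most electrophilic carbonyl faster than to the alkene or the aryl acetate, so the E-allylic alcohol should form with the acetate intact.

Step 3
Reactants: 4 4-O-acetylconiferyl alcohol; 5 bromoacetyl bromide
Product: 6 (E)-3-(4-acetoxy-3-methoxyphenyl)allyl bromoacetate
Conditions: BrCH2COBr, NaHCO3, MeCN, 0 °C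
Reagents that add atoms: bromoacetyl bromide (5), BrCC(Br)=O
Why: O-acylation of the primary allylic alcohol by the acid bromide with bicarbonate as acid scavenger (esterification) is fast at 0 °C and leaves the aryl acetate and the alkene untouched.

Step 4
Reactants: 6 (E)-3-(4-acetoxy-3-methoxyphenyl)allyl bromoacetate
Product: 7 (E)-3-(4-acetoxy-3-methoxyphenyl)allyl diazoacetate
Conditions: TsNHNHTs, DBU, THF, 0 °C
Reagents that add atoms: N,N'-ditosylhydrazine, Cc1ccc(cc1)S(=O)(=O)NNS(=O)(=O)c1ccc(C)cc1
Why: The bromoacetate N-alkylates N,N'-ditosylhydrazine and DBU then eliminates two sulfinate groups (diazoacetate synthesis from a bromoacetate, a Bamford–Stevens-type elimination) within minutes at 0 °C, a window short and mild enough for the aryl acetate and the allylic ester.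

Step 5
Reactants: 7 (E)-3-(4-acetoxy-3-methoxyphenyl)allyl diazoacetate
Product: 8 (1S,5R,6R)-6-(4-acetoxy-3-methoxyphenyl)-3-oxabicyclo[3.1.0]hexan-2-one (aryl exo; bicycle C1, C5 and C6 are C3, C4 and C6 of the lactone numbering)
Conditions: Rh2(4R-MPPIM)4 (1 mol %), CH2Cl2, reflux, 7 added slowly by syringe pump
Reagents that add atoms: none
Why: The divalent rhodium carboxamidate decomposes 7 to an electrophilic rhodium carbene, which adds to the tethered E-alkene in a concerted, asynchronous and stereospecific [2+1] cycloaddition that forms C3–C4 and the temporary C3–C6 bond together. The closest known reaction type is the enantioselective intramolecular cyclopropanation of trans-disubstituted allylic diazoacetates with chiral dirhodium carboxamidates, for which the imidazolidinone ligand MPPIM is the matched choice. The five-membered lactone closes in a 5-exo sense by bonding of the carbene carbon to the proximal alkene carbon C4 and the three-membered ring closes by the bond to the distal carbon C6, the three-atom ester tether allowing only a cis ring fusion. C3 and C4 are set together by the chiral ligand pocket, which selects the alkene face, and C6 is set relative to them by the E geometry of the alkene, which is carried over intact and places the aryl group exo. The step needs enantioface selectivity and chemoselectivity for cyclopropanation over carbene dimerisation and attack on the arene; the first is secured by the catalyst, the second by slow addition of 7 at high dilution and by the acetoxy group, which makes the arene less nucleophilic.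

Step 6
Reactants: 8 (1S,5R,6R)-6-(4-acetoxy-3-methoxyphenyl)-3-oxabicyclo[3.1.0]hexan-2-one
Product: 9 (4R)-4-[(R)-(4-acetoxy-3-methoxyphenyl)(hydroxy)methyl]oxolan-2-one
Conditions: TfOH (0.2 equiv), H2O (10 equiv), (CF3)2CHOH/CH2Cl2, dilute, 0 °C → rt
Reagents that add atoms: water, O
Why: Protonation of the lactone carbonyl polarises the C3–C6 bond, the only cyclopropane bond aligned with the carbonyl π system and the one that ends at the aryl-bearing carbon, and water attacks C6 anti to the departing C3 in an SN2-like homo-conjugate addition (acid-promoted nucleophilic ring opening of a donor–acceptor cyclopropane), so the exo-aryl centre should be inverted to the (R)-carbinol beside (R)-C4 while the acetoxy group keeps the aryl too weak a donor for a free benzylic cation.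

Step 7
Reactants: 9 (4R)-4-[(R)-(4-acetoxy-3-methoxyphenyl)(hydroxy)methyl]oxolan-2-one
Product: 10 (4R)-4-[(R)-hydroxy(4-hydroxy-3-methoxyphenyl)methyl]oxolan-2-one
Conditions: N2H4·H2O (1.2 equiv), THF, 0 °C
Reagents that add atoms: none
Why: Hydrazinolysis of a phenolic acetate (chemoselective aminolysis of an aryl ester) is much faster than attack on the γ-lactone at 0 °C, and the near-neutral medium should neither ionise C6 nor move the lactone to the C6 hydroxyl.

Step 8
Reactants: 10 (4R)-4-[(R)-hydroxy(4-hydroxy-3-methoxyphenyl)methyl]oxolan-2-one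
Product: 11 (4R)-4-[(R)-(tert-butyldimethylsilyloxy)(4-tert-butyldimethylsilyloxy-3-methoxyphenyl)methyl]oxolan-2-one
Conditions: TBSCl, imidazole, cat. DMAP, DMF, rt
Reagents that add atoms: tert-butyldimethylsilyl chloride, CC(C)(C)[Si](C)(C)Cl
Why: Imidazole-mediated silylation (silyl ether formation) caps the phenol and the secondary benzylic alcohol in one operation, giving protection that withstands amide bases and removing the hydroxyl that could otherwise relactonise.

Step 9
Reactants: 11 (4R)-4-[(R)-(tert-butyldimethylsilyloxy)(4-tert-butyldimethylsilyloxy-3-methoxyphenyl)methyl]oxolan-2-one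
Product: 13 (3R,4S)-4-[(R)-(tert-butyldimethylsilyloxy)(4-tert-butyldimethylsilyloxy-3-methoxyphenyl)methyl]-3-hydroxyoxolan-2-one (3-OH trans to the C4 substituent), via potassium enolate 12 (not isolated)
Conditions: KN(SiMe3)2, THF, −78 °C; 2-(phenylsulfonyl)-3-phenyloxaziridine, −78 °C; aq. NH4Cl
Reagents that add atoms: 2-(phenylsulfonyl)-3-phenyloxaziridine, O=S(=O)(c1ccccc1)N1OC1c1ccccc1
Why: The potassium enolate of the lactone is oxidised at C3 by the N-sulfonyloxaziridine (oxaziridine hydroxylation of an enolate), oxygen entering anti to the bulky C4 substituent to give the 3,4-trans hydroxy lactone, a configuration of no consequence because C3 is made planar again in step 13.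

Step 10
Reactants: 14 vanillin
Product: 15 4-(tert-butyldimethylsilyloxy)-3-methoxybenzaldehyde
Conditions: TBSCl, imidazole, CH2Cl2, rt
Reagents that add atoms: tert-butyldimethylsilyl chloride, CC(C)(C)[Si](C)(C)Cl
Why: Silylation of the phenol with a silyl chloride and imidazole (silyl ether formation) proceeds without touching the aldehyde.

Step 11
Reactants: 15 4-(tert-butyldimethylsilyloxy)-3-methoxybenzaldehyde
Product: 16 4-(tert-butyldimethylsilyloxy)-3-methoxybenzyl alcohol
Conditions: NaBH4, MeOH, 0 °C
Reagents that add atoms: none
Why: Borohydride reduction of the aromatic aldehyde to the benzylic alcohol (hydride reduction) is fast at 0 °C and the aryl silyl ether should survive the short exposure to methanol.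

Step 12
Reactants: 16 4-(tert-butyldimethylsilyloxy)-3-methoxybenzyl alcohol
Product: 17 4-(tert-butyldimethylsilyloxy)-3-methoxybenzyl bromide (used freshly prepared)
Conditions: CBr4, PPh3, CH2Cl2, 0 °C
Reagents that add atoms: carbon tetrabromide, BrC(Br)(Br)Br
Why: The Appel reaction converts the benzylic alcohol to the bromide under neutral conditions that spare the aryl silyl ether, which matters because the product is an electron-rich, acid-sensitive benzylic halide.

Step 13
Reactants: 13 (3R,4S)-3-hydroxy lactone; 17 4-(tert-butyldimethylsilyloxy)-3-methoxybenzyl bromide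
Product: 19 (3S,4R)-3-[4-(tert-butyldimethylsilyloxy)-3-methoxybenzyl]-4-[(R)-(tert-butyldimethylsilyloxy)(4-tert-butyldimethylsilyloxy-3-methoxyphenyl)methyl]-3-hydroxyoxolan-2-one, via dilithium enediolate 18 (not isolated)
Conditions: LiN(iPr)2 (2.3 equiv), THF/DMPU, −78 → −40 °C; 17, −78 → −20 °C; aq. NH4Cl
Reagents that add atoms: 4-(tert-butyldimethylsilyloxy)-3-methoxybenzyl bromide (17), COc1cc(CBr)ccc1O[Si](C)(C)C(C)(C)C
Why: Two equivalents of LiN(iPr)2 give the alkoxide–enolate dianion of the α-hydroxy lactone, which the reactive benzylic bromide alkylates at carbon (alkylation of an α-hydroxy carbonyl dianion) on the face anti to the large C4 substituent, so that the benzyl group ends trans to C6 and the hydroxyl cis, which is the (3S) configuration.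

Step 14
Reactants: 19 tris-silyl ether of the target
Product: 20 target, (3S,4R)-3-hydroxy-4-[(R)-hydroxy(4-hydroxy-3-methoxyphenyl)methyl]-3-(4-hydroxy-3-methoxybenzyl)oxolan-2-one
Conditions: Bu4NF, AcOH (1:1, 3.5 equiv), THF, 0 °C → rt
Reagents that add atoms: none
Why: Fluoride cleaves the two aryl silyl ethers and the benzylic silyl ether (fluoride-mediated desilylation) while acetic acid keeps phenoxide and alkoxide concentrations low, so that neither quinone methide formation at C6 nor migration of the lactone should occur and no stereocentre is touched.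

**Compound list**

1 | ferulic acid | COc1cc(/C=C/C(=O)O)ccc1O | starting material
2 | 4-O-acetylferulic acid, (E)-3-(4-acetoxy-3-methoxyphenyl)prop-2-enoic acid | COc1cc(/C=C/C(=O)O)ccc1OC(C)=O | intermediate
3 | (E)-3-(4-acetoxy-3-methoxyphenyl)prop-2-enoyl chloride | COc1cc(/C=C/C(=O)Cl)ccc1OC(C)=O | intermediate
4 | 4-O-acetylconiferyl alcohol, (E)-4-(3-hydroxyprop-1-enyl)-2-methoxyphenyl acetate | COc1cc(/C=C/CO)ccc1OC(C)=O | intermediate
5 | bromoacetyl bromide | BrCC(Br)=O | starting material
6 | (E)-3-(4-acetoxy-3-methoxyphenyl)allyl bromoacetate | COc1cc(/C=C/COC(=O)CBr)ccc1OC(C)=O | intermediate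
7 | (E)-3-(4-acetoxy-3-methoxyphenyl)allyl diazoacetate | COc1cc(/C=C/COC(=O)C=[N+]=[N-])ccc1OC(C)=O | intermediate
8 | (1S,5R,6R)-6-(4-acetoxy-3-methoxyphenyl)-3-oxabicyclo[3.1.0]hexan-2-one, aryl exo | O=C1OC[C@@H]2[C@@H](c3ccc(OC(C)=O)c(OC)c3)[C@H]12 | intermediate
9 | (4R)-4-[(R)-(4-acetoxy-3-methoxyphenyl)(hydroxy)methyl]oxolan-2-one | O=C1OC[C@@H](C1)[C@@H](O)c1ccc(OC(C)=O)c(OC)c1 | intermediate
10 | (4R)-4-[(R)-hydroxy(4-hydroxy-3-methoxyphenyl)methyl]oxolan-2-one | O=C1OC[C@@H](C1)[C@@H](O)c1ccc(O)c(OC)c1 | intermediate
11 | (4R)-4-[(R)-(tert-butyldimethylsilyloxy)(4-tert-butyldimethylsilyloxy-3-methoxyphenyl)methyl]oxolan-2-one | O=C1OC[C@@H](C1)[C@@H](O[Si](C)(C)C(C)(C)C)c1ccc(O[Si](C)(C)C(C)(C)C)c(OC)c1 | intermediate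
12 | potassium enolate of 11 (C2–C3 enolate, C4 and C6 as in 11) | [K+].[O-]C1=C[C@H](CO1)[C@@H](O[Si](C)(C)C(C)(C)C)c1ccc(O[Si](C)(C)C(C)(C)C)c(OC)c1 | intermediate
13 | (3R,4S)-4-[(R)-(tert-butyldimethylsilyloxy)(4-tert-butyldimethylsilyloxy-3-methoxyphenyl)methyl]-3-hydroxyoxolan-2-one, 3-OH trans to the C4 substituent | O=C1OC[C@@H]([C@H]1O)[C@@H](O[Si](C)(C)C(C)(C)C)c1ccc(O[Si](C)(C)C(C)(C)C)c(OC)c1 | intermediate
14 | vanillin | COc1cc(C=O)ccc1O | starting material
15 | 4-(tert-butyldimethylsilyloxy)-3-methoxybenzaldehyde | COc1cc(C=O)ccc1O[Si](C)(C)C(C)(C)C | intermediate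
16 | 4-(tert-butyldimethylsilyloxy)-3-methoxybenzyl alcohol | COc1cc(CO)ccc1O[Si](C)(C)C(C)(C)C | intermediate
17 | 4-(tert-butyldimethylsilyloxy)-3-methoxybenzyl bromide | COc1cc(CBr)ccc1O[Si](C)(C)C(C)(C)C | intermediate
18 | dilithium enediolate of 13 (C3 alkoxide and C2–C3 enolate, C4 and C6 as in 13) | [Li+].[Li+].[O-]C1=C([O-])[C@H](CO1)[C@@H](O[Si](C)(C)C(C)(C)C)c1ccc(O[Si](C)(C)C(C)(C)C)c(OC)c1 | intermediate
19 | (3S,4R)-3-[4-(tert-butyldimethylsilyloxy)-3-methoxybenzyl]-4-[(R)-(tert-butyldimethylsilyloxy)(4-tert-butyldimethylsilyloxy-3-methoxyphenyl)methyl]-3-hydroxyoxolan-2-one | COc1cc(C[C@@]2(O)C(=O)OC[C@@H]2[C@@H](O[Si](C)(C)C(C)(C)C)c2ccc(O[Si](C)(C)C(C)(C)C)c(OC)c2)ccc1O[Si](C)(C)C(C)(C)C | intermediate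
20 | (3S,4R)-3-hydroxy-4-[(R)-hydroxy(4-hydroxy-3-methoxyphenyl)methyl]-3-(4-hydroxy-3-methoxybenzyl)oxolan-2-one (CNP0352022.1) | COc1cc(C[C@@]2(O)C(=O)OC[C@@H]2[C@@H](O)c2ccc(O)c(OC)c2)ccc1O | target

**Count and risks**

Total step count: 14. Longest linear sequence: 11 steps (steps 1–9, 13 and 14, from ferulic acid); the benzyl bromide arm from vanillin is 3 steps (10–12).

Steps most likely to fail:

1. Step 6 (ring opening). Part of the reaction may run through ionisation at benzylic C6 instead of backside attack, or the product alcohol may re-ionise in the acidic fluorinated medium; water then enters from both faces and the C6 configuration is eroded. Acid-catalysed migration of the lactone onto the new hydroxyl is a second drain. Fallback: the centre is set by reagent control instead of by the opening. Setting out from 9 (as its mixture of C6 epimers), Dess–Martin oxidation (NaHCO3-buffered, CH2Cl2) should give the aryl ketone (4R)-4-(4-acetoxy-3-methoxybenzoyl)oxolan-2-one F1. Corey–Bakshi–Shibata reduction with (S)-2-methyl-CBS-oxazaborolidine and BH3·SMe2 at low temperature, the aryl group acting as the large substituent, should then return (6R)-configured 9, where the route is rejoined. Both operations are non-basic, which matters because C4 is enolisable in F1.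

2. Step 13 (enediolate benzylation). The second deprotonation next to the alkoxide may be incomplete, or the bromide may be consumed by O-alkylation and by excess amide base, so that 13 is returned or its benzyl ether forms. Fallback: the hydroxyl is capped and a simple mono-enolate is alkylated. Setting out from 13, TESOTf and 2,6-lutidine should give the triethylsilyl ether (3R,4R)-4-[(R)-(tert-butyldimethylsilyloxy)(4-tert-butyldimethylsilyloxy-3-methoxyphenyl)methyl]-3-(triethylsilyloxy)oxolan-2-one F2. KN(SiMe3)2 in THF at −78 °C followed by 17 should alkylate anti to the C4 substituent to give the 3-O-triethylsilyl ether of 19 F3. Bu4NF/AcOH as in step 14 then removes all four silyl groups, and the route is rejoined at the target 20.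

3. Step 4 (diazoacetate formation). The amidine base may attack the aryl acetate; the freed para-hydroxycinnamyl ester would then expel its carboxylate through a quinone methide and the substrate would be lost. Fallback: the diazoacetate is made directly from the alcohol with a weaker base. Setting out from 4 (steps 3 and 4 are bypassed), acylation with glyoxylic acid chloride p-toluenesulfonylhydrazone and N,N-dimethylaniline in CH2Cl2 at 0 °C should give, in the flask, the glyoxylate ester (E)-3-(4-acetoxy-3-methoxyphenyl)allyl 2-(2-tosylhydrazinylidene)acetate F4. Et3N then induces loss of sulfinate (Bamford–Stevens-type fragmentation) to give 7, where the route is rejoined.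

Further compounds
F1 | step 6 | (4R)-4-(4-acetoxy-3-methoxybenzoyl)oxolan-2-one | O=C1OC[C@@H](C1)C(=O)c1ccc(OC(C)=O)c(OC)c1
F2 | step 13 | (3R,4R)-4-[(R)-(tert-butyldimethylsilyloxy)(4-tert-butyldimethylsilyloxy-3-methoxyphenyl)methyl]-3-(triethylsilyloxy)oxolan-2-one | O=C1OC[C@@H]([C@H]1O[Si](CC)(CC)CC)[C@@H](O[Si](C)(C)C(C)(C)C)c1ccc(O[Si](C)(C)C(C)(C)C)c(OC)c1
F3 | step 13 | (3S,4R)-3-[4-(tert-butyldimethylsilyloxy)-3-methoxybenzyl]-4-[(R)-(tert-butyldimethylsilyloxy)(4-tert-butyldimethylsilyloxy-3-methoxyphenyl)methyl]-3-(triethylsilyloxy)oxolan-2-one | COc1cc(C[C@@]2(O[Si](CC)(CC)CC)C(=O)OC[C@@H]2[C@@H](O[Si](C)(C)C(C)(C)C)c2ccc(O[Si](C)(C)C(C)(C)C)c(OC)c2)ccc1O[Si](C)(C)C(C)(C)C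
F4 | step 4 | (E)-3-(4-acetoxy-3-methoxyphenyl)allyl 2-(2-tosylhydrazinylidene)acetate | COc1cc(/C=C/COC(=O)C=NNS(=O)(=O)c2ccc(C)cc2)ccc1OC(C)=O
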